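**Plan**

Ring numbering: C1 (C=O), C2 (OH), C3 (hexadecyl), C4 (C=O), C5 (OH), C6 (H).
Enabling feature: C2-C3-C4-C5 is an unbroken four-carbon run carrying three oxygens and the chain. This is the skeleton of a 2-alkyl-4-alkoxyacetoacetate, which can be unmasked as an electron-rich diene. C1-C6 carries one oxygen and one hydrogen and maps onto a terminal ynone whose acetyl group is a masked C1 oxygen.
Retrosynthesis: cut the C5 O-methyl bond (vinylogous ester hydrolysis), take the quinone back to a benzenetriol, and return C1-O to C1-acetyl (Dakin). Then cut ring bonds C1-C2 and C5-C6 ([4+2]), and last the C3-chain bond (acetoacetate alkylation).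
Forward: the chain is joined first (step 1) and the keto ester is silylated twice to the diene (steps 2 and 3). The only ring closes and aromatises in step 4, and steps 5 and 6 set the oxidation level and free the last hydroxyl.
Stereochemistry: the target has no stereocentre and no stereogenic double bond. The racemic centre of the keto ester, the diene geometry and the two centres of the cycloadduct are all erased.

Key step: step 4

Assumption: the hydroxyquinone is taken as the 2,5-dihydroxy-1,4-benzoquinone tautomer drawn in the target structure.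

**Route**

Step 1
Reactants: 1 methyl 4-methoxy-3-oxobutanoate; 2 1-iodohexadecane
Product: 3 methyl 2-hexadecyl-4-methoxy-3-oxobutanoate (racemic)
Conditions: 1 (1.3 equiv), K2CO3 (1.5 equiv), acetone, reflux
Reagents that add atoms: none
Why: Acetoacetic ester alkylation, in which K2CO3 reversibly removes only the doubly activated alpha-proton of 1 (future ring C3) and the soft enolate displaces iodide from the primary halide at carbon (SN2), a slight excess of 1 holding back dialkylation; the new centre is racemic and disappears in step 2.

Step 2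
Reactants: 3 methyl 2-hexadecyl-4-methoxy-3-oxobutanoate
Product: 4 methyl 2-hexadecyl-4-methoxy-3-(trimethylsilyloxy)but-2-enoate (E/Z mixture)
Conditions: Me3SiCl (1.8 equiv), Et3N (1.8 equiv), toluene, rt, 72 h; filtration under Ar
Reagents that add atoms: chlorotrimethylsilane, C[Si](C)(C)Cl
Why: Silyl enol ether formation by soft enolisation, in which Et3N takes the acidic alpha-proton of the 1,3-dicarbonyl unit and the oxophilic silicon captures the ketone oxygen (future C4-O) to give the ester-conjugated beta-silyloxy enoate, the usual first stage of bis(silyloxy)diene preparation, which also works for 2-alkyl acetoacetates.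

Step 3
Reactants: 4 methyl 2-hexadecyl-4-methoxy-3-(trimethylsilyloxy)but-2-enoate
Product: 6 2-hexadecyl-1,4-dimethoxy-1,3-bis(trimethylsilyloxy)buta-1,3-diene (mixture of geometric isomers), via lithium dienolate 5 (not isolated)
Conditions: LiN(iPr)2 (1.3 equiv, commercial solution), THF, −78 °C, 1 h; Me3SiCl (1.5 equiv), −78 °C → rt; hexane, filtration under Ar; used crude
Reagents that add atoms: chlorotrimethylsilane, C[Si](C)(C)Cl
Why: Vinylogous deprotonation and O-silylation, in which the only protons of 4 acidified through the enoate are those of the CH2OMe group (future C5), so LiN(iPr)2 should give the extended dienolate 5, which Me3SiCl traps on the ester oxygen to form the ketene silyl acetal terminus (future C2), the standard second stage of 1-alkoxy-1,3-bis(silyloxy)diene synthesis.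

Step 4
Reactants: 6 2-hexadecyl-1,4-dimethoxy-1,3-bis(trimethylsilyloxy)buta-1,3-diene; 7 3-butyn-2-one
Product: 9 1-(3-hexadecyl-2,4-dihydroxy-5-methoxyphenyl)ethan-1-one, via cyclohexadiene cycloadduct 8 (not isolated)
Conditions: 7 (1.5 equiv), BHT (cat.), toluene, rt → 80 °C, sealed vessel, Ar; then 1 M HCl, THF, rt
Reagents that add atoms: none
Why: The diene 6, whose HOMO is raised by four oxygen donors, and the electron-poor ynone 7 should combine in a normal-electron-demand, concerted but strongly asynchronous Diels-Alder reaction in which C5-C6 forms ahead of C1-C2, so the six-membered carbocycle closes in one intermolecular [4+2] event (in the stepwise limit, Mukaiyama-Michael addition followed by attack of the allenolate carbon on the silyloxycarbenium ion gives the same ring). The closest known reaction type is the cycloaddition of 1-alkoxy-1,3-bis(silyloxy)butadienes with acetylenic esters and ketones, an established entry to beta-resorcylate and acylresorcinol rings. The one selectivity needed is regiochemical: C5 is the vinylogous carbon of a ketene acetal, fed by both C2 oxygens and the C4 silyloxy group, which together outweigh the opposing C5 methoxy donor, and it pairs with the unsubstituted beta-carbon of 7 that carries the largest LUMO coefficient, while the fully substituted C2 bonds late to the acyl-bearing carbon, so the acetyl group lands on C1, ortho to the C2 oxygen and para to the C4 oxygen. In 8 only the C2 ketal can ionise to an oxygen-stabilised cation, so acid should expel methanol from C2 together with the C5 hydrogen and leave the C5 methoxy group in place, and hydrolysis of the two silyl ethers completes the aromatisation. The two stereocentres of 8 (C2 and C5) and the geometry of 6 are uncontrolled, which does not matter because the arene erases them.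

Step 5
Reactants: 9 1-(3-hexadecyl-2,4-dihydroxy-5-methoxyphenyl)ethan-1-one
Product: 12 3-hexadecyl-2-hydroxy-5-methoxycyclohexa-2,5-diene-1,4-dione, via aryl acetate 10 (not isolated), via benzenetriol 11 (not isolated)
Conditions: 30% aq H2O2 (1.2 equiv), NaOH (3.5 equiv), THF-H2O, 0 °C → rt, Ar; 1 M HCl, extraction into EtOAc; FeCl3 (2.2 equiv), H2O-EtOAc, rt
Reagents that add atoms: hydrogen peroxide, OO
Why: Dakin oxidation, in which hydroperoxide adds to the acetyl carbonyl and the aryl group, made a strong migrating group by its ortho (C2) and para (C4) phenoxides, shifts to oxygen to give acetate 10, which is saponified in the flask to triol 11, whose para-related C1 and C4 hydroxyls are then dehydrogenated by trivalent iron to the more stable para-quinone tautomer.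

Step 6
Reactants: 12 3-hexadecyl-2-hydroxy-5-methoxycyclohexa-2,5-diene-1,4-dione
Product: 13 3-hexadecyl-2,5-dihydroxycyclohexa-2,5-diene-1,4-dione (target)
Conditions: 2 M NaOH (5 equiv), 1,4-dioxane-H2O, 70 °C, Ar; then 2 M HCl
Reagents that add atoms: sodium hydroxide, [Na+].[OH-]
Why: Saponification of a vinylogous ester by addition-elimination, in which hydroxide adds to C5, methoxide leaves and the resonance-stabilised dianion resists further attack until acidification, a hydrolysis that is routine for 2,5-dialkoxy-3-alkyl-1,4-benzoquinones.

**Compound list**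

1 | methyl 4-methoxy-3-oxobutanoate | COCC(=O)CC(=O)OC | starting material
2 | 1-iodohexadecane | CCCCCCCCCCCCCCCCI | starting material
3 | methyl 2-hexadecyl-4-methoxy-3-oxobutanoate (racemic) | CCCCCCCCCCCCCCCCC(C(=O)COC)C(=O)OC | intermediate
4 | methyl 2-hexadecyl-4-methoxy-3-(trimethylsilyloxy)but-2-enoate (E/Z mixture) | CCCCCCCCCCCCCCCCC(C(=O)OC)=C(COC)O[Si](C)(C)C | intermediate
5 | lithium 2-hexadecyl-1,4-dimethoxy-3-(trimethylsilyloxy)buta-1,3-dien-1-olate (not isolated) | CCCCCCCCCCCCCCCCC(=C(OC)[O-])C(O[Si](C)(C)C)=COC.[Li+] | intermediate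
6 | 2-hexadecyl-1,4-dimethoxy-1,3-bis(trimethylsilyloxy)buta-1,3-diene (geometric isomers) | CCCCCCCCCCCCCCCCC(=C(OC)O[Si](C)(C)C)C(O[Si](C)(C)C)=COC | intermediate
7 | 3-butyn-2-one | CC(=O)C#C | starting material
8 | 1-[5-hexadecyl-3,6-dimethoxy-4,6-bis(trimethylsilyloxy)cyclohexa-1,4-dien-1-yl]ethan-1-one (diastereomer mixture, not isolated) | CCCCCCCCCCCCCCCCC1=C(O[Si](C)(C)C)C(OC)C=C(C(C)=O)C1(OC)O[Si](C)(C)C | intermediate
9 | 1-(3-hexadecyl-2,4-dihydroxy-5-methoxyphenyl)ethan-1-one | CCCCCCCCCCCCCCCCc1c(O)c(C(C)=O)cc(OC)c1O | intermediate
10 | 3-hexadecyl-2,4-dihydroxy-5-methoxyphenyl acetate (not isolated) | CCCCCCCCCCCCCCCCc1c(O)c(OC(C)=O)cc(OC)c1O | intermediate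
11 | 3-hexadecyl-5-methoxybenzene-1,2,4-triol (not isolated) | CCCCCCCCCCCCCCCCc1c(O)c(O)cc(OC)c1O | intermediate
12 | 3-hexadecyl-2-hydroxy-5-methoxycyclohexa-2,5-diene-1,4-dione | CCCCCCCCCCCCCCCCC1=C(O)C(=O)C=C(OC)C1=O | intermediate
13 | 3-hexadecyl-2,5-dihydroxycyclohexa-2,5-diene-1,4-dione (CNP0283865.0) | CCCCCCCCCCCCCCCCC1=C(O)C(=O)C=C(O)C1=O | target

Total step count: 6.
Longest linear sequence: 6 steps (from 1 or 2 to 13).

**Steps most likely to fail**

Step 4.
- **Risk:** Cycloaddition of the tetrasubstituted diene may be slower than its protodesilylation and the polymerisation of 7.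
- **Risk:** The geometric isomer whose C5 methoxy group points into the s-cis cavity may not react.
- **Risk:** The C5 methoxy donor may erode the regioselectivity.
- **Risk:** Silanol rather than methanol may be expelled from the ketal carbon.
- **Fallback:** This gives up ring construction in favour of directed metalation of a preformed arene; it sets out from 2 and comes back at 13. Commercial 1,2,4,5-tetramethoxybenzene is lithiated between two methoxy groups (nBuLi, THF, 0 °C) to (2,3,5,6-tetramethoxyphenyl)lithium F1. F1 is alkylated by 2 to 3-hexadecyl-1,2,4,5-tetramethoxybenzene F2. Oxidative demethylation with (NH4)2Ce(NO3)6 in MeCN-H2O should give 3-hexadecyl-2,5-dimethoxy-1,4-benzoquinone F3. The NaOH conditions of step 6 then cleave both vinylogous esters to 13.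

Step 5.
- **Risk:** Hydroperoxide may add only slowly to a chelated ketone that is deactivated by two phenoxides.
- **Risk:** Alkaline peroxide may over-oxidise the very electron-rich ring once it is formed, by ring cleavage or Hooker-type degradation of the chain.
- **Fallback:** This replaces the alkaline Dakin step by a Baeyer-Villiger oxidation of a protected ketone under non-basic conditions; it sets out from 9 and comes back at 10. Both phenols are benzylated (BnBr, K2CO3, DMF, 70 °C) to 1-[2,4-bis(benzyloxy)-3-hexadecyl-5-methoxyphenyl]ethan-1-one F4. mCPBA in CH2Cl2 moves the trialkoxyaryl group to oxygen to give 2,4-bis(benzyloxy)-3-hexadecyl-5-methoxyphenyl acetate F5. Hydrogenolysis (H2, Pd/C, EtOAc) releases 10. In this variant 10 can be handled, and it is then saponified under argon and oxidised with FeCl3 as in the second half of step 5.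

Step 3.
- **Risk:** Vinylogous deprotonation may be incomplete, and C-silylation may compete.
- **Risk:** The diene cannot be distilled or chromatographed, so it may lose its trimethylsilyl groups by hydrolysis during isolation.
- **Fallback:** This avoids the strong base and uses a sturdier silyl group, so the diene can be purified; it sets out from 3 and comes back at 9. Double soft enolisation of 3 with tBuMe2SiOTf (2.4 equiv) and Et3N in Et2O (0 °C → rt) should give 1,3-bis(tert-butyldimethylsilyloxy)-2-hexadecyl-1,4-dimethoxybuta-1,3-diene F6, bypassing 4 and 5. Heating F6 with 7 in toluene gives 1-[4,6-bis(tert-butyldimethylsilyloxy)-5-hexadecyl-3,6-dimethoxycyclohexa-1,4-dien-1-yl]ethan-1-one F7. Et3N·3HF in THF desilylates and aromatises F7 to 9.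

**Further compounds**

F1 | step 4 | (2,3,5,6-tetramethoxyphenyl)lithium | [Li]c1c(OC)c(OC)cc(OC)c1OC
F2 | step 4 | 3-hexadecyl-1,2,4,5-tetramethoxybenzene | CCCCCCCCCCCCCCCCc1c(OC)c(OC)cc(OC)c1OC
F3 | step 4 | 3-hexadecyl-2,5-dimethoxycyclohexa-2,5-diene-1,4-dione | CCCCCCCCCCCCCCCCC1=C(OC)C(=O)C=C(OC)C1=O
F4 | step 5 | 1-[2,4-bis(benzyloxy)-3-hexadecyl-5-methoxyphenyl]ethan-1-one | CCCCCCCCCCCCCCCCc1c(OCc2ccccc2)c(C(C)=O)cc(OC)c1OCc3ccccc3
F5 | step 5 | 2,4-bis(benzyloxy)-3-hexadecyl-5-methoxyphenyl acetate | CCCCCCCCCCCCCCCCc1c(OCc2ccccc2)c(OC(C)=O)cc(OC)c1OCc3ccccc3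
F6 | step 3 | 1,3-bis(tert-butyldimethylsilyloxy)-2-hexadecyl-1,4-dimethoxybuta-1,3-diene (geometric isomers) | CCCCCCCCCCCCCCCCC(=C(OC)O[Si](C)(C)C(C)(C)C)C(O[Si](C)(C)C(C)(C)C)=COC
F7 | step 3 | 1-[4,6-bis(tert-butyldimethylsilyloxy)-5-hexadecyl-3,6-dimethoxycyclohexa-1,4-dien-1-yl]ethan-1-one (diastereomer mixture) | CCCCCCCCCCCCCCCCC1=C(O[Si](C)(C)C(C)(C)C)C(OC)C=C(C(C)=O)C1(OC)O[Si](C)(C)C(C)(C)C
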